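7.95 s: that is the relaxation half-life of L with E in dawn, far shorter than the run, so you may treat L and E as one pool split by the equilibrium constant.

all flasks: time 80 s

| run | X | L | remark |
|---|---|---|---|
| midnight | 1.0 mM (fed, over 1.0 min) | 1.30 equiv | all else is in the flask from the start; the feed brings no volume worth counting |
| noon | 1.0 mM | 1.30 equiv | everything together at the start |
| dawn | 1.0 mM | 1.30 equiv (fed, over 1.0 min) | all else is in the flask from the start; the feed brings no volume worth counting |

    L ⇌ E (K1 = 0.38, k1 = 0.024 /s)
    L + G → L.G (k2 = 1.4 /M/s)
    X + L → Q + D (k3 = 10 /M/s)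
    L + Q → G + D (k4 = 44 /M/s)
    Q → Z (k5 = 0.017 /s)

1. the best flask by amount of G, in percent of the X charged; "all alike" if 1.5 percentage points covers them all (midnight / noon / dawn / all alike)
2. amount of G at the end, in percent of the X charged, midnight
3. amount of G at the end, in percent of the X charged, noon
4. amount of G at the end, in percent of the X charged, dawn

My reckoning freezes c(L). I guess that 0.5 equiv of the pool is spent by mid-run, which leaves

c(L) = 0.580 mM

Q then has two exits, each a time constant for you: L takes it on to G in 39.2 s, and it leaks to Z in 58.8 s. Their ratio tK/tT = 1.50 is the selectivity factor, and from it comes φ, the share of Q that goes on to G: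

φ = tK/(tK + tT) = 60.0%

G has a half-life of 6.3 min in noon by its own loss step, with the other concentrations as charged, and that is longer than the run, so I drop that loss. X turns over with the time constant tX = 172 s. A feed costs about half its length, on average, so

G ≈ φ(1 − exp(−t/tX))

noon: 22.3%
midnight: 15.1%
dawn: 15.1%

So I pick noon. The forecast also says noon, with 13.5% for midnight, 21% for noon and 15% for dawn, on the ground that “feeding either one delays Q”.

The simulation gives noon as the best flask, with 13.5% for midnight, 20.7% for noon and 13.5% for dawn.

In noon at 80.0 s, G and L.G against Z read as a share of 63.0%, beside φ of 60.0%. Now take the neighbour, dawn with 5.20 equiv of L. The same reckoning gives c(L) = 3.41 mM and φ = 89.8%. That flask holds G 56.7%, L.G 7.26% and Z 11.1% at 80.0 s, a share of 85.2%.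

(The numbers were chosen freely, and the outcome is calculated.)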